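In the eta run, which was this very flask followed so far, the left-handed product read 7.4% at 0.833 min. None of the solid reagent stood in solution at the start, so I took this first product to come from the partner as the solid dissolved. In the middle, from 1.50 min to 3.00 min, the reading gained 13 percentage points. From 3.00 min to 5.00 min it gained 2 points, a slower pace. At the end, from 5.00 min to 10.0 min, it moved 0.2 points, with a scatter of 0.3 points on each reading.

| setting | eta | flask |
|---|---|---|
| left-handed substrate | 0.0010 M | 0.0010 M |
| right-handed substrate | 0.0010 M | 0.0010 M |
| solid reagent | 1.1 mM | 1.10 mM |
| remark | the very flask that is asked about, followed so far |  |
| time |  | 10 min |

- eta (time / min: left-handed product / %): 0.833: 7.4; 1.50: 14.6; 3.00: 27.1; 5.00: 29.1; 10.0: 28.9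

(each reading ± 0.3 percentage points)

- partner is single-handed; left-handed substrate and right-handed substrate are mirror images of each other, charged as a racemate, each of them at the stated concentration
- as a solid, counted per litre of solution: solid reagent
- removed left-handed product is counted in
- what was read earlier has a scatter of 0.3 percentage points, one standard deviation
- at the start none of the solid reagent is in solution
- additions bring no volume worth counting
- the handed part of partner does not stay in what it makes, so the products of the two hands are mirror images too

- alder: at 10 min add left-handed substrate, 50.0% of the amount charged, then wait 5.0 min
- cedar: change nothing and wait 5.0 min more
- ash: at 10 min take out 90% of the left-handed product then present, then wait 5.0 min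

* left-handed product, in percent of the left-handed substrate and right-handed substrate together first charged, at 10 min
* which option adds most left-handed product ("none" when 2 percentage points or less is all one gets) (alder / cedar / ash / none)
* left-handed product present, with what was taken out counted in, in percent of the left-handed substrate and right-handed substrate together first charged, after alder
* left-handed product present, with what was taken out counted in, in percent of the left-handed substrate and right-handed substrate together first charged, after cedar

The last two readings averaged 29.0%, or 0.580 mM of left-handed product. That was less than the 1 mM of left-handed substrate charged, so I took the solid reagent as the limiting reagent. Dividing by its charge gave 0.527 mol of left-handed product per mol of solid reagent charged, which I call the reagent yield φ. I froze φ. No option puts in solid reagent, so my reckoning gave no gain from any of them and left the flask at 29.0%.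

The forecast gave 29% (28.7% to 29.3%) for now, 29% for g1, 29% for g2 and none for best: “With the reagent gone, extra substrate, more time or product removal yield nothing”.

The flask gave 28.9%, g1 28.9%, g2 28.9% and best none, with 0% of the solid reagent left at 10.0 min.

    partner + left-handed substrate → left-handed product (k = 18.8 M⁻¹ s⁻¹)
    partner + right-handed substrate → right-handed product (k = 6.26 M⁻¹ s⁻¹)
    left-handed substrate ⇌ right-handed substrate (k = 0.00720 s⁻¹)
    solid reagent ⇌ partner, rate k4*(cs4 - [partner]) while solid is left; crystals form when [partner] > cs4 (solubility = 0.950 mM, k = 0.0124 s⁻¹)
    partner → decomposed reagent (k = 0.00725 s⁻¹)

With everything else held, the answer to now shifted by 5 points at 0.892 mM and at 1.32 mM of solid reagent, and, with all amounts held, at a reading time of 2.34 min; at the higher charge φ gives a rise of 5.8 points. For the neighbouring flask, charged with 0.0028 M of solid reagent, φ gave 73.8% of left-handed product. That flask stood at 59.0%, with 0.00111 M of decomposed reagent, so its reagent yield was 0.421.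

The data were computed for an exercise, noise included.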